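**Conventions.** Ring atoms carry the numbering of the target: C1 (quaternary fusion carbon with methyl), C2, C3, C4 (isopropyl carbinol), C5 (fusion CH), C6 (aroyloxy carbon), C7, C8 (methyl-bearing alkene carbon), C9, C10 (free carbinol). β is the face of the C1 methyl group, α the opposite face. "Daucane" denotes the target skeleton with this numbering (methyl on C1 and C8, isopropyl on C4); the carbon attached to C1 is called C15. TES = triethylsilyl.

**Assumption.** The ortho methoxy group does not change the sense of induction of the phosphoric acid catalyst in step 1, so the (S)-acid gives the (S)-carbinol as with simple aromatic aldehydes.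

## Analysis of the target

The target is a daucane sesquiterpenoid ester: a cyclopentane (C1–C5) trans-fused through C1–C5 to a cycloheptene (C1, C5–C10, alkene C8=C9), with methyl groups on C1 and C8, an isopropyl carbinol at C4, a free allylic alcohol at C10 and a 4-methoxybenzoate at C6. It has five stereocentres. The C4 hydroxyl is β (syn to the C1 methyl, isopropyl α), H5 is α (trans ring fusion), and both secondary oxygens, at C6 and C10, are α; C5 lies between two fully substituted carbons, C1 and C4. The sensitive relationships all involve C6: the C4 hydroxyl is β to it (an aldol that can cleave or dehydrate whenever C6 is a ketone), the C8=C9 alkene is β,γ to it (it moves into conjugation in a 6-ketone), and C6 and C10 are both secondary carbinols of which only one is to be acylated. The difficulty is therefore to build a seven-membered ring with a quaternary carbon and a tertiary carbinol on either side of the ring-fusion CH, and then to oxygenate C6 and C10 differently. The strategy rests on one feature: the six contiguous ring carbons C5–C10 carry exactly the substituents of a 1-alkyl-2-methoxy-4-methylbenzene (C4 on C5, oxygen on C6, methyl on C8), and C1 is the only atom of the seven-membered ring outside this set. The seven-membered ring is thus a benzene ring plus one carbon; if that carbon is a carbene tethered to C4 through C2 and C3, its insertion into the C5–C10 bond closes both rings at once.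

## Retrosynthetic reasoning

**C6–O acyl bond and C10–O–Si bond.** Target 34 is traced to its 10-O-triethylsilyl ether 33, and this to diol 31 and acid chloride 32. The ester is cut last because an aroyl ester would not survive the hydride, base and reducing steps that precede it. C10 must be silylated at that point because C6 and C10 are both secondary, whereas the tertiary C4 hydroxyl needs no protection against acylation.

**C6–H bond.** Alcohol 31 comes from ketone 30. A ketone at C6 is the natural oxidation level of an aryl ether carbon after dearomatisation. It also lets the free C4 hydroxyl, which is β and 1,3 to C6, deliver hydride to the β face so that the new oxygen ends up α; an external hydride would be steered to the other face by the axial C1 methyl.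

**C10–O bond and the position of the alkene.** Ketone 30 is the silyl ether of 29. Compound 29 is the product of reductive opening of the γ,δ-epoxy enone 28 at its allylic C9–O bond, and 28 comes from dienone 27 by epoxidation of the distal C9=C10 bond. These two steps turn the 7,9-dien-6-one that the arene leaves behind into the 10-hydroxy-8-ene of the target without a separate alkene transposition. The forward reactions must epoxidise the α face and protonate at C7 rather than C9.

**C5–H bond.** Dienone 27 is the hydrolysis product of methyl enol ether 25, with the C4 silyl ether removed in the same operation via 26. The enol ether is what remains of the anisole oxygen. Keeping C5 trigonal until here postpones the ring-fusion stereocentre to a stage at which it is α to a ketone and can settle in the trans-fused arrangement, where C6 is cis to the C4 oxygen and not to the isopropyl group.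

**C1 substituent (functional-group change).** The C1 methyl of 25 derives from the ester of 21 through alcohol 22, aldehyde 23 and hydrazone 24. The carbene carbon needs an acceptor group, so a carboxyl carbon at C1 is unavoidable. It is reduced directly after the key step, when nothing else is reducible, and through a hydrazone, because a cation or radical on C15 would be captured by the adjacent enol ether or vinyl groups.

**C1–C5 and C1–C10 (key disconnection).** Removing C1 from between C5 and C10 in triene 21 restores the benzene ring and leaves a carbene at C1: diazo ester 18. These are the only two bonds whose cleavage turns the seven-membered ring into a simple arene substitution pattern. One reaction then makes two rings, two C–C bonds and the quaternary stereocentre. It must add the carbenoid to the unsubstituted ortho carbon, on the arene face dictated by C4, faster than hydride migrates from C2.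

**C1=N2 and C1–C2 (chain assembly).** Diazo ester 18 comes from ester 14 by diazo transfer. The chain beyond C4 needs four carbons (C3, C2, C1 and the carboxyl carbon). Two come from the allyl group of 11 and two from acrylate 12, joined by cross-metathesis to 13 and then saturated. This keeps the stereogenic step simple and avoids carrying an ester through organolithium chemistry.

**C4–isopropyl bond.** Silyl ether 11 is the protected form of tertiary alcohol 10, which is cut at the C4–isopropyl bond to carbamate 5 and boronic ester 6. An enantioselective addition to a carbonyl group flanked by an ortho-substituted aryl and an isopropyl group would have to tell apart two branched groups of similar size. The 1,2-migration on boron (through 7, 8 and 9) is stereospecific instead, so C4 simply inherits the configuration of a secondary carbinol. A triethylsilyl ether is chosen for C4 because it must survive hydride, strong base and a carbenoid over seven steps and still leave with fluoride.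

**C4–C3 bond.** Carbamate 5 derives from alcohol 4, made from aldehyde 1 and allylboronate 2 through borate 3. Starting from the aldehyde fixes the arene pattern (oxygen ortho, methyl para to the benzylic carbon) without any regiochemical question.

## Alternatives that were turned down

**Alternative 1:** The C6–O ester bond and the C8=C9 π bond are formed together with cleavage of a C6–C8 bond. The seven-membered ring is thus contracted, in the retrosynthetic sense, to a six-membered ring carrying a cyclopropane (C6–C7–C8) and a 9,10-cyclic sulfate. In the forward key step an anisate nucleophile attacks C6 while the C9–O bond ionises, giving the 10-O-sulfate monoester A1, which needs only hydrolysis.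
- For: the ester is installed directly with inversion at C6, C10 comes from a diol, the two secondary hydroxyls never need differentiating, and ring expansion and alkene placement are merged. On the end game it is stronger than the chosen route, whose last six steps serve exactly these purposes.
- Against: C9 is a cyclopropylcarbinyl centre, and such cations are captured by direct substitution at C9, by opening toward the primary C7 (which keeps the six-membered ring) or by opening toward C6. C6 is a secondary carbon next to the congested C5, and a weakly nucleophilic carboxylate should prefer C7 or C9 unless only the C6–C8 bond is aligned with the leaving group. The substrate needs seven defined stereocentres on a cyclopropane-fused bicycle, so it is not shorter to make.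
- Comparison: the regiochemical gamble falls on the last C–O bond formation, on the most valuable intermediate. The chosen route places its uncertain step at step 8 and builds the carbon skeleton in it.

**Alternative 2:** C5–C6 and C4–O are disconnected through an isoxazoline that masks the C4-hydroxy/C6-keto aldol; the seven-membered ring is closed later between C9 and C10. In the forward key step a nitrile oxide whose carbon is C6, carrying the C7–C9 iodoalkenyl arm, adds to the trisubstituted C4=C5 alkene of a cyclopentene that already holds the quaternary C1, giving isoxazoline A2.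
- For: it is convergent, the cis delivery of carbon and oxygen gives the correct C4/C5 relationship by mechanism, and the isoxazoline protects the retro-aldol-prone pair until late, which is a real weakness of the chosen route. Every step has close precedent, which the chosen key step lacks.
- Against: the dipolarophile is a trisubstituted alkene next to a quaternary carbon, a poor partner for an intermolecular nitrile oxide that dimerises readily. Facial selectivity must come from the small difference between a methyl and a silyloxymethyl group on C1. C1 must first be made as an enantioenriched quaternary centre by separate chemistry. Reductive N–O cleavage must spare an alkenyl iodide before a ring closure that also has to set C10.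
- Comparison: it trades one unprecedented step for several selectivity questions spread over the synthesis, and needs more steps to assemble its fragments than the eight that lead to 21.

**Alternative 3:** The C1–C5 bond is traced back to a C1–C6 bond of a decalin of the Robinson-annulation (Wieland–Miescher) type. In the forward key step a strong alkoxide base deprotonates the C6 hydroxyl of a 6-hydroxy-5-sulfonate and C1 migrates from C6 to C5 anti to the leaving group, giving the trans-fused hydroazulen-6-one A3 with the C10 oxygen and the C8=C9 alkene in place.
- For: the decalin is available enantiopure with the quaternary C1 already set, the shift is stereospecific and long established for hydroazulenes, and A3 already has C5, C10 and the alkene correct. On predictability of the key step and on control of C1, C5 and C10 it is stronger than the chosen route.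
- Against: the C8 methyl, the C10 oxygen and a stereodefined diol monosulfonate must first be installed on the decalin, a long linear sequence. The β,γ-unsaturated ketone of A3 is formed under strongly basic conditions that favour conjugation. C4 is left for last, as addition of an isopropyl nucleophile to a hindered, enolisable cyclopentanone 1,3 to the C6 carbonyl, which is prone to enolisation, reduction and retro-aldol cleavage.
- Comparison: the chosen route sets C4 first by a stereospecific reaction, uses it to control C1, and reaches the bicyclic skeleton in eight steps; what it gives up is precedent.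

Key step: step 8

## Route

Step 1
Reactants: 1 2-methoxy-4-methylbenzaldehyde; 2 allylboronic acid pinacol ester
Product: 4 (S)-1-(2-methoxy-4-methylphenyl)but-3-en-1-ol, via O-boryl ether 3 (not isolated)
Conditions: 2 (1.2 equiv), (S)-TRIP [(S)-3,3′-bis(2,4,6-triisopropylphenyl)-1,1′-binaphthyl-2,2′-diyl hydrogen phosphate] (5 mol%), toluene, −30 °C; aq. NaHCO3
Reagents that add atoms: none
Why: Chiral phosphoric acid-catalysed allylboration of an aromatic aldehyde through a chair six-membered transition state in which the acid binds a boronate oxygen and the formyl hydrogen; the (S)-acid should expose the face of 1 that leads to the (S)-carbinol, and aqueous work-up cleaves borate 3.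

Step 2
Reactants: 4 (S)-1-(2-methoxy-4-methylphenyl)but-3-en-1-ol
Product: 5 (S)-1-(2-methoxy-4-methylphenyl)but-3-en-1-yl N,N-diisopropylcarbamate
Conditions: iPr2NC(O)Cl, Et3N, CH2Cl2, reflux
Reagents that add atoms: N,N-diisopropylcarbamoyl chloride, CC(C)N(C(C)C)C(Cl)=O
Why: Carbamoylation of a secondary benzylic alcohol; the carbamate is the directing and leaving group of the next step and the stereocentre is not touched.

Step 3
Reactants: 5 (S)-1-(2-methoxy-4-methylphenyl)but-3-en-1-yl N,N-diisopropylcarbamate; 6 isopropylboronic acid pinacol ester
Product: 10 (R)-3-(2-methoxy-4-methylphenyl)-2-methylhex-5-en-3-ol, via lithiated carbamate 7 (not isolated), via boronate complex 8 (not isolated), via tertiary boronic ester 9 (not isolated)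
Conditions: s-BuLi, Et2O, −78 °C; 6, −78 °C; MgBr2, MeOH, −78 °C → rt; then aq. NaOH, H2O2, THF, 0 °C → rt
Reagents that add atoms: hydrogen peroxide, OO
Why: Lithiation–borylation of a secondary benzylic carbamate: directed deprotonation with retention gives 7, which is configurationally stable at −78 °C and adds to boron of 6 with retention (8); the isopropyl group then migrates from boron to carbon anti to the departing carbamate (1,2-metallate rearrangement, inversion) to give 9, and oxidation of the C–B bond proceeds with retention, so the (S)-carbamate gives the (R)-carbinol. MgBr2/MeOH speeds the migration in the hindered boronate and suppresses its reversal.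

Step 4
Reactants: 10 (R)-3-(2-methoxy-4-methylphenyl)-2-methylhex-5-en-3-ol
Product: 11 (R)-triethyl{[3-(2-methoxy-4-methylphenyl)-2-methylhex-5-en-3-yl]oxy}silane
Conditions: Et3SiOTf, 2,6-lutidine, CH2Cl2, −78 → 0 °C
Reagents that add atoms: triethylsilyl trifluoromethanesulfonate, CC[Si](CC)(CC)OS(=O)(=O)C(F)(F)F
Why: Silylation of a hindered tertiary alcohol with a silyl triflate under buffered conditions, which avoids ionisation of the electron-rich benzylic C–O bond; the silyl ether later prevents O–H insertion of the carbenoid.

Step 5
Reactants: 11 (R)-triethyl{[3-(2-methoxy-4-methylphenyl)-2-methylhex-5-en-3-yl]oxy}silane; 12 methyl acrylate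
Product: 13 methyl (2E,5R)-5-(2-methoxy-4-methylphenyl)-6-methyl-5-(triethylsilyloxy)hept-2-enoate
Conditions: 12 (5 equiv), second-generation Hoveyda–Grubbs catalyst RuCl2(H2IMes)(=CH-C6H4-2-OiPr) (5 mol%), CH2Cl2, 40 °C
Reagents that add atoms: none
Why: Cross-metathesis of a terminal alkene with an electron-poor acrylate is selective for the cross product and the E-enoate; it supplies C1 and the carboxyl carbon.

Step 6
Reactants: 13 methyl (2E,5R)-5-(2-methoxy-4-methylphenyl)-6-methyl-5-(triethylsilyloxy)hept-2-enoate
Product: 14 methyl (R)-5-(2-methoxy-4-methylphenyl)-6-methyl-5-(triethylsilyloxy)heptanoate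
Conditions: H2 (1 atm), 5% Pd/C, EtOAc, rt
Reagents that add atoms: none
Why: Heterogeneous hydrogenation of a conjugated disubstituted alkene; the arene and the hindered tertiary benzylic silyl ether should not react at 1 atm in ethyl acetate.

Step 7
Reactants: 14 methyl (R)-5-(2-methoxy-4-methylphenyl)-6-methyl-5-(triethylsilyloxy)heptanoate; 15 4-acetamidobenzenesulfonyl azide
Product: 18 methyl (R)-2-diazo-5-(2-methoxy-4-methylphenyl)-6-methyl-5-(triethylsilyloxy)heptanoate, via lithium enolate 16 (not isolated), via trifluoroacetyl ester 17 (not isolated)
Conditions: LiN(SiMe3)2, THF, −78 °C; CF3CO2CH2CF3; 5% aq. HCl work-up; then 15, Et3N, H2O (1 equiv), MeCN, rt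
Reagents that add atoms: none
Why: Detrifluoroacetylative diazo transfer: a simple ester does not accept a diazo group directly, so enolate 16 is C-trifluoroacetylated to 17, whose activated methine adds to the sulfonyl azide; fragmentation expels the trifluoroacetyl group on the sulfonamide nitrogen.

Step 8
Reactants: 18 methyl (R)-2-diazo-5-(2-methoxy-4-methylphenyl)-6-methyl-5-(triethylsilyloxy)heptanoate
Product: 21 methyl 6-methoxy-4β-(triethylsilyloxy)dauca-5,7,9-trien-15-oate, via rhodium carbenoid 19 (not isolated), via norcaradiene 20 (not isolated)
Conditions: Rh2(PTTL)4 (dirhodium tetrakis[N-phthaloyl-tert-leucinate], 1 mol%, enantiomer matched to 18), toluene, −78 °C, slow addition of 18, then −78 → −40 °C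
Reagents that add atoms: none
Why: Proposed new method: loss of N2 from 18 at the dirhodium carboxylate gives the electrophilic carbenoid 19, whose carbon C1 is held by the C2–C3–C4 tether above the ipso carbon C5 and adds across the C5–C10 π bond of the electron-rich arene to give norcaradiene 20; 20 then opens by a thermal disrotatory 6π electrocyclic reaction (C5–C10 cleavage) to cycloheptatriene 21. The closest known reaction types are the intramolecular Buchner reaction of aryl-tethered diazo ketones under Rh2(OAc)4 and the low-temperature cyclopropanation of alkenes with α-alkyl-α-diazo esters under Rh2(PTTL)4; an α-alkyl-α-diazo ester has not been shown to add to a tethered arene in this way. The five-membered ring closes in the 5-exo mode (C1 bonds to C5 while C10 stays outside the new ring), and the seven-membered ring is not closed end to end but arises by one-carbon expansion of the benzene ring through the [2+1] addition and the electrocyclic opening. The only new stereocentre is C1 and it is decided by the arene face that is attacked: when the tether swings over one face, one of the two other C4 substituents must lie close to the arene plane beside the ortho methoxy group and the other must stand perpendicular on the far face, so the isopropyl group should take the far position and the slimmer C4–O bond the in-plane one; since the ester is necessarily the endo substituent of the cyclopropane, this places it syn to the C4 oxygen, and the chiral pocket of the catalyst is meant to reinforce this substrate bias. Regioselectivity (C10, not the methoxy-bearing C6) should follow from the reluctance of carbenoids to add to a substituted arene carbon. Chemoselectivity over 1,2-hydride migration from C2 relies on the bulky carboxylate ligands, −78 °C and the intramolecular trap, and selectivity over insertion into the isopropyl C–H bond or attack on the ether oxygen relies on the crowding and inductive deactivation of that methine by the neighbouring C–O bond, on the shielding of the oxygen by the triethylsilyl group and on the activation of the arene by its methoxy and methyl groups.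

Step 9
Reactants: 21 methyl 6-methoxy-4β-(triethylsilyloxy)dauca-5,7,9-trien-15-oate
Product: 22 6-methoxy-4β-(triethylsilyloxy)dauca-5,7,9-trien-15-ol
Conditions: LiAlH4, THF, 0 °C
Reagents that add atoms: none
Why: Hydride reduction of a methyl ester to the primary alcohol; enol ether, triene and silyl ether are inert to LiAlH4.

Step 10
Reactants: 22 6-methoxy-4β-(triethylsilyloxy)dauca-5,7,9-trien-15-ol
Product: 23 6-methoxy-4β-(triethylsilyloxy)dauca-5,7,9-trien-15-al
Conditions: Dess–Martin periodinane, NaHCO3, CH2Cl2, 0 °C → rt
Reagents that add atoms: none
Why: Dess–Martin oxidation of a neopentyl primary alcohol under bicarbonate buffer, which protects the acid-labile enol ether; the aldehyde has no α-hydrogen, so it cannot epimerise.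

Step 11
Reactants: 23 6-methoxy-4β-(triethylsilyloxy)dauca-5,7,9-trien-15-al
Product: 25 6-methoxy-4β-(triethylsilyloxy)dauca-5,7,9-triene, via hydrazone 24 (not isolated)
Conditions: N2H4·H2O, EtOH, rt; concentrate; KOtBu, DMSO, 23 °C
Reagents that add atoms: none
Why: Wolff–Kishner reduction through the preformed hydrazone 24 with KOtBu in DMSO at room temperature; C15 passes through an anionic diazene and never becomes a cation or a radical, so neither participation of the enol ether nor a 1,2-vinyl shift can intervene.

Step 12
Reactants: 25 6-methoxy-4β-(triethylsilyloxy)dauca-5,7,9-triene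
Product: 27 4β-hydroxy-5αH-dauca-7,9-dien-6-one, via silyl ketone 26 (not isolated)
Conditions: 48% aq. HF, MeCN, 0 °C → rt
Reagents that add atoms: water, O
Why: Enol ether hydrolysis by rate-limiting protonation at C5 gives the C6 oxocarbenium ion and, with water, ketone 26; the slower fluoride cleavage of the hindered silyl ether follows only after the enol ether, which would make the C4 oxygen an allylic leaving group, is gone. C5 is set here: the proton should arrive from the α face, opposite the C1 methyl and the C4 silyloxy group, and the trans-fused ketone should also be the more stable epimer because C6 is then cis to the C4 oxygen rather than to the isopropyl group.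

Step 13
Reactants: 27 4β-hydroxy-5αH-dauca-7,9-dien-6-one
Product: 28 9α,10α-epoxy-4β-hydroxy-5αH-dauc-7-en-6-one
Conditions: mCPBA, NaHCO3, CH2Cl2, 0 °C
Reagents that add atoms: 3-chloroperoxybenzoic acid, OOC(=O)c1cccc(Cl)c1
Why: Peracid epoxidation of a 2,4-dienone takes place at the γ,δ-alkene (C9=C10) because the α,β-alkene is deactivated by the carbonyl group; the reagent should approach the α face, anti to the axial C1 methyl, which fixes C9 and C10.

Step 14
Reactants: 28 9α,10α-epoxy-4β-hydroxy-5αH-dauc-7-en-6-one
Product: 29 4β,10α-dihydroxy-5αH-dauc-8-en-6-one
Conditions: SmI2 (2.2 equiv), THF/MeOH, −78 °C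
Reagents that add atoms: none
Why: Reductive opening of a γ,δ-epoxy enone: electron transfer to the enone cleaves the allylic C9–O bond, the alkene moves to C8=C9, and methanol protonates kinetically at C7, α to the carbonyl. The C10–O bond is not touched, so C10 keeps its α configuration.

Step 15
Reactants: 29 4β,10α-dihydroxy-5αH-dauc-8-en-6-one
Product: 30 4β-hydroxy-10α-(triethylsilyloxy)-5αH-dauc-8-en-6-one
Conditions: Et3SiCl, imidazole, DMF, 0 °C
Reagents that add atoms: chlorotriethylsilane, CC[Si](Cl)(CC)CC
Why: Silylation distinguishes the secondary allylic C10 hydroxyl from the tertiary C4 hydroxyl, which does not react with a silyl chloride; a weak base at 0 °C is used so that the β,γ-alkene does not move into conjugation, and any transannular hemiketal between O10 and C6 is drained through the open form.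

Step 16
Reactants: 30 4β-hydroxy-10α-(triethylsilyloxy)-5αH-dauc-8-en-6-one
Product: 31 10α-(triethylsilyloxy)-5αH-dauc-8-ene-4β,6α-diol
Conditions: Me4NBH(OAc)3, MeCN/AcOH (1:1), −30 °C
Reagents that add atoms: none
Why: Hydroxyl-directed reduction of a β-hydroxy ketone (Evans–Saksena reduction): an acetate on boron is exchanged for the C4 hydroxyl, which is β and cis to C6 on the five-membered ring, and hydride is delivered intramolecularly to the β face of the carbonyl, giving the 6α-alcohol (1,3-anti to the C4 oxygen).

Step 17
Reactants: 31 10α-(triethylsilyloxy)-5αH-dauc-8-ene-4β,6α-diol; 32 4-methoxybenzoyl chloride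
Product: 33 4β-hydroxy-10α-(triethylsilyloxy)-5αH-dauc-8-en-6α-yl 4-methoxybenzoate
Conditions: 32, DMAP, Et3N, CH2Cl2, 0 °C → rt
Reagents that add atoms: none
Why: DMAP-catalysed acylation of the only free secondary hydroxyl; the tertiary C4 hydroxyl is inert under these conditions and C10 is silylated.

Step 18
Reactants: 33 4β-hydroxy-10α-(triethylsilyloxy)-5αH-dauc-8-en-6α-yl 4-methoxybenzoate
Product: 34 4β,10α-dihydroxy-5αH-dauc-8-en-6α-yl 4-methoxybenzoate
Conditions: HF·pyridine, pyridine, THF, 0 °C
Reagents that add atoms: none
Why: Fluoride cleavage of a secondary triethylsilyl ether under buffered conditions that leave the ester and the allylic alcohol untouched.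

## Compound list

1 | 2-methoxy-4-methylbenzaldehyde | O=Cc1ccc(C)cc1OC | starting material
2 | allylboronic acid pinacol ester (2-allyl-4,4,5,5-tetramethyl-1,3,2-dioxaborolane) | C=CCB1OC(C)(C)C(C)(C)O1 | starting material
3 | O-pinacolboryl ether of 4, formed in the flask in step 1 | C=CC[C@H](OB1OC(C)(C)C(C)(C)O1)c1ccc(C)cc1OC | intermediate
4 | (S)-1-(2-methoxy-4-methylphenyl)but-3-en-1-ol | C=CC[C@H](O)c1ccc(C)cc1OC | intermediate
5 | (S)-1-(2-methoxy-4-methylphenyl)but-3-en-1-yl N,N-diisopropylcarbamate | C=CC[C@H](OC(=O)N(C(C)C)C(C)C)c1ccc(C)cc1OC | intermediate
6 | isopropylboronic acid pinacol ester (2-isopropyl-4,4,5,5-tetramethyl-1,3,2-dioxaborolane) | CC(C)B1OC(C)(C)C(C)(C)O1 | starting material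
7 | lithiated carbamate (lithium in the place of the benzylic hydrogen of 5), formed in the flask in step 3 | C=CC[C@]([Li])(OC(=O)N(C(C)C)C(C)C)c1ccc(C)cc1OC | intermediate
8 | lithium boronate complex of 7 and 6 (boron in the place of lithium), formed in the flask in step 3 | C=CC[C@]([B-]1(C(C)C)OC(C)(C)C(C)(C)O1)(OC(=O)N(C(C)C)C(C)C)c1ccc(C)cc1OC.[Li+] | intermediate
9 | (S)-2-[3-(2-methoxy-4-methylphenyl)-2-methylhex-5-en-3-yl]-4,4,5,5-tetramethyl-1,3,2-dioxaborolane, formed in the flask in step 3 | C=CC[C@@](B1OC(C)(C)C(C)(C)O1)(C(C)C)c1ccc(C)cc1OC | intermediate
10 | (R)-3-(2-methoxy-4-methylphenyl)-2-methylhex-5-en-3-ol | C=CC[C@@](O)(C(C)C)c1ccc(C)cc1OC | intermediate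
11 | (R)-triethyl{[3-(2-methoxy-4-methylphenyl)-2-methylhex-5-en-3-yl]oxy}silane | C=CC[C@@](O[Si](CC)(CC)CC)(C(C)C)c1ccc(C)cc1OC | intermediate
12 | methyl acrylate | C=CC(=O)OC | starting material
13 | methyl (2E,5R)-5-(2-methoxy-4-methylphenyl)-6-methyl-5-(triethylsilyloxy)hept-2-enoate | COC(=O)/C=C/C[C@@](O[Si](CC)(CC)CC)(C(C)C)c1ccc(C)cc1OC | intermediate
14 | methyl (R)-5-(2-methoxy-4-methylphenyl)-6-methyl-5-(triethylsilyloxy)heptanoate | COC(=O)CCC[C@@](O[Si](CC)(CC)CC)(C(C)C)c1ccc(C)cc1OC | intermediate
15 | 4-acetamidobenzenesulfonyl azide | CC(=O)Nc1ccc(cc1)S(=O)(=O)N=[N+]=[N-] | starting material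
16 | lithium enolate of 14, formed in the flask in step 7 | COC(O[Li])=CCC[C@@](O[Si](CC)(CC)CC)(C(C)C)c1ccc(C)cc1OC | intermediate
17 | methyl (5R)-5-(2-methoxy-4-methylphenyl)-6-methyl-5-(triethylsilyloxy)-2-(trifluoroacetyl)heptanoate (either C2 epimer), used crude in step 7 | COC(=O)C(C(=O)C(F)(F)F)CC[C@@](O[Si](CC)(CC)CC)(C(C)C)c1ccc(C)cc1OC | intermediate
18 | methyl (R)-2-diazo-5-(2-methoxy-4-methylphenyl)-6-methyl-5-(triethylsilyloxy)heptanoate | COC(=O)C(=[N+]=[N-])CC[C@@](O[Si](CC)(CC)CC)(C(C)C)c1ccc(C)cc1OC | intermediate
19 | dirhodium carbenoid at C1 derived from 18 (only the carbene-bearing rhodium atom of the Rh2(PTTL)4 core is written), formed in the flask in step 8 | COC(=O)C(=[Rh])CC[C@@](O[Si](CC)(CC)CC)(C(C)C)c1ccc(C)cc1OC | intermediate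
20 | norcaradiene valence isomer of 21 (cyclopropane C1–C5–C10, alkenes C6=C7 and C8=C9, ester syn to the C4 oxygen), formed in the flask in step 8 | COC1=CC(C)=C[C@@H]2[C@@]3(C(=O)OC)CC[C@@](O[Si](CC)(CC)CC)(C(C)C)[C@@]123 | intermediate
21 | methyl 6-methoxy-4β-(triethylsilyloxy)dauca-5,7,9-trien-15-oate (C1 ester β, C5=C6 methyl enol ether, C7=C8, C9=C10) | COC1=C2[C@](O[Si](CC)(CC)CC)(C(C)C)CC[C@]2(C(=O)OC)C=CC(C)=C1 | intermediate
22 | 6-methoxy-4β-(triethylsilyloxy)dauca-5,7,9-trien-15-ol | COC1=C2[C@](O[Si](CC)(CC)CC)(C(C)C)CC[C@]2(CO)C=CC(C)=C1 | intermediate
23 | 6-methoxy-4β-(triethylsilyloxy)dauca-5,7,9-trien-15-al | COC1=C2[C@](O[Si](CC)(CC)CC)(C(C)C)CC[C@]2(C=O)C=CC(C)=C1 | intermediate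
24 | hydrazone of 23, used crude in step 11 | COC1=C2[C@](O[Si](CC)(CC)CC)(C(C)C)CC[C@]2(C=NN)C=CC(C)=C1 | intermediate
25 | 6-methoxy-4β-(triethylsilyloxy)dauca-5,7,9-triene | COC1=C2[C@](O[Si](CC)(CC)CC)(C(C)C)CC[C@]2(C)C=CC(C)=C1 | intermediate
26 | 4β-(triethylsilyloxy)-5αH-dauca-7,9-dien-6-one, formed in the flask in step 12 | O=C1C=C(C)C=C[C@@]2(C)CC[C@@](O[Si](CC)(CC)CC)(C(C)C)[C@H]12 | intermediate
27 | 4β-hydroxy-5αH-dauca-7,9-dien-6-one | O=C1C=C(C)C=C[C@@]2(C)CC[C@@](O)(C(C)C)[C@H]12 | intermediate
28 | 9α,10α-epoxy-4β-hydroxy-5αH-dauc-7-en-6-one | O=C1C=C(C)[C@H]3O[C@H]3[C@@]2(C)CC[C@@](O)(C(C)C)[C@H]12 | intermediate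
29 | 4β,10α-dihydroxy-5αH-dauc-8-en-6-one | O=C1CC(C)=C[C@@H](O)[C@@]2(C)CC[C@@](O)(C(C)C)[C@H]12 | intermediate
30 | 4β-hydroxy-10α-(triethylsilyloxy)-5αH-dauc-8-en-6-one | O=C1CC(C)=C[C@@H](O[Si](CC)(CC)CC)[C@@]2(C)CC[C@@](O)(C(C)C)[C@H]12 | intermediate
31 | 10α-(triethylsilyloxy)-5αH-dauc-8-ene-4β,6α-diol | O[C@H]1CC(C)=C[C@@H](O[Si](CC)(CC)CC)[C@@]2(C)CC[C@@](O)(C(C)C)[C@H]12 | intermediate
32 | 4-methoxybenzoyl chloride | COc1ccc(cc1)C(Cl)=O | starting material
33 | 4β-hydroxy-10α-(triethylsilyloxy)-5αH-dauc-8-en-6α-yl 4-methoxybenzoate | COc1ccc(C(=O)O[C@H]2CC(C)=C[C@@H](O[Si](CC)(CC)CC)[C@@]3(C)CC[C@@](O)(C(C)C)[C@H]23)cc1 | intermediate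
34 | 4β,10α-dihydroxy-5αH-dauc-8-en-6α-yl 4-methoxybenzoate (CNP0211568.1) | COc1ccc(C(=O)O[C@H]2CC(C)=C[C@@H](O)[C@@]3(C)CC[C@@](O)(C(C)C)[C@H]23)cc1 | target

## Step count and weakest steps

Total step count: 18. Longest linear sequence: 18 steps (1 to 34); the route is linear, and 2, 6, 12, 15 and 32 are used as bought.

**Step 8 (key step, new method).** The most likely failure is that 1,2-hydride migration from C2 consumes the carbenoid before it reaches the arene, since an arene is a poorer trap than the alkenes for which the low-temperature protocol is established. Facial selectivity may also erode if neither enantiomer of the catalyst suits the substrate bias; the achiral Rh2(O2CCPh3)4 would be tried first. Addition at the methoxy-bearing bond or insertion into the isopropyl methine may also compete.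

The fallback uses known chemistry, the intramolecular Buchner reaction of aryl-tethered α-diazo ketones under Rh2(OAc)4, which also tolerates a methyl group on the diazo carbon. It sets out from 11 and comes back at 25. Ozonolysis of 11 (O3, CH2Cl2, −78 °C; PPh3) would give (R)-3-(2-methoxy-4-methylphenyl)-4-methyl-3-(triethylsilyloxy)pentanal F1. Addition of EtMgBr gives (5R)-5-(2-methoxy-4-methylphenyl)-6-methyl-5-(triethylsilyloxy)heptan-3-ol F2, and Dess–Martin oxidation gives (R)-5-(2-methoxy-4-methylphenyl)-6-methyl-5-(triethylsilyloxy)heptan-3-one F3. Kinetic enolisation on the less hindered ethyl side (LiN(SiMe3)2, −78 °C) and trifluoroacetylation give (6R)-1,1,1-trifluoro-6-(2-methoxy-4-methylphenyl)-3,7-dimethyl-6-(triethylsilyloxy)octane-2,4-dione F4. With 15 and Et3N this gives (R)-2-diazo-5-(2-methoxy-4-methylphenyl)-6-methyl-5-(triethylsilyloxy)heptan-3-one F5. Rh2(OAc)4 in CH2Cl2 should convert it into 6-methoxy-4β-(triethylsilyloxy)dauca-5,7,9-trien-2-one F6, in which C1 already carries the methyl group; the same conformational argument places that methyl syn to the C4 oxygen. Wolff–Kishner reduction of the C2 carbonyl through the C2 hydrazone of F6 F7 (conditions of step 11, warmed if needed) returns to 25 and makes steps 5 to 11 unnecessary.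

**Step 12.** Protonation at C5 may occur from the β face and the cis-fused ketone may not equilibrate in weak acid. Alternatively the C4–O bond, allylic to the enol ether, may ionise, or the β-hydroxy ketone may dehydrate or cleave on long exposure to acid. The fallback separates the operations and changes the way C5 is set. From 25 only the enol ether is hydrolysed (dilute aqueous oxalic acid, THF, 0 °C) and 26 is isolated. C5 is equilibrated with DBU in toluene while the aldol oxygen is still silylated, so that retro-aldol cleavage is blocked. The silyl ether is then cleaved with buffered HF·pyridine to come back at 27. This fallback makes no compound outside the list (F0).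

**Step 11.** Under KOtBu/DMSO the double bonds of the trienyl ether may migrate by deprotonation at the C8 methyl, or hydrazone formation at the neopentyl aldehyde may stall or give azine. The fallback leaves strong base altogether. From 23 the 4-methylbenzenesulfonylhydrazone of 23 F8 is formed (TsNHNH2, THF, rt), reduced at C=N with catecholborane (CHCl3, 0 °C) and decomposed with NaOAc·3H2O at reflux. Loss of sulfinate and N2 gives 25.

**Step 13.** The peracid may attack the trisubstituted C7=C8 bond, approach the β face, or cause Baeyer–Villiger oxidation. The fallback installs the C10 oxygen by conjugate addition instead of epoxidation. From 27, copper-catalysed 1,6-boration (CuCl, a bisphosphine, NaOtBu, bis(pinacolato)diboron, MeOH, THF) should place boron on C10 anti to the C1 methyl and move the alkene to C8=C9, giving 4β-hydroxy-10α-(4,4,5,5-tetramethyl-1,3,2-dioxaborolan-2-yl)-5αH-dauc-8-en-6-one F9. Oxidation with NaBO3·4H2O (retention) comes back at 29, bypassing 28 and step 14.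

**Step 16.** Ligand exchange at the hindered tertiary hydroxyl may be slow, so that undirected hydride attack from the less hindered α face competes and the C6 epimer forms. The fallback accepts α-face attack and inverts afterwards. From 30, LiBH(s-Bu)3 (THF, −78 °C) gives 10α-(triethylsilyloxy)-5αH-dauc-8-ene-4β,6β-diol F10. Mitsunobu esterification with 4-methoxybenzoic acid (PPh3, diisopropyl azodicarboxylate, toluene) inverts C6 and comes back at 33, replacing step 17 as well.

## Further compounds

F1 | step 8 | (R)-3-(2-methoxy-4-methylphenyl)-4-methyl-3-(triethylsilyloxy)pentanal | O=CC[C@@](O[Si](CC)(CC)CC)(C(C)C)c1ccc(C)cc1OC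
F2 | step 8 | (5R)-5-(2-methoxy-4-methylphenyl)-6-methyl-5-(triethylsilyloxy)heptan-3-ol (either C3 epimer) | CCC(O)C[C@@](O[Si](CC)(CC)CC)(C(C)C)c1ccc(C)cc1OC
F3 | step 8 | (R)-5-(2-methoxy-4-methylphenyl)-6-methyl-5-(triethylsilyloxy)heptan-3-one | CCC(=O)C[C@@](O[Si](CC)(CC)CC)(C(C)C)c1ccc(C)cc1OC
F4 | step 8 | (6R)-1,1,1-trifluoro-6-(2-methoxy-4-methylphenyl)-3,7-dimethyl-6-(triethylsilyloxy)octane-2,4-dione (either C3 epimer) | CC(C(=O)C(F)(F)F)C(=O)C[C@@](O[Si](CC)(CC)CC)(C(C)C)c1ccc(C)cc1OC
F5 | step 8 | (R)-2-diazo-5-(2-methoxy-4-methylphenyl)-6-methyl-5-(triethylsilyloxy)heptan-3-one | CC(=[N+]=[N-])C(=O)C[C@@](O[Si](CC)(CC)CC)(C(C)C)c1ccc(C)cc1OC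
F6 | step 8 | 6-methoxy-4β-(triethylsilyloxy)dauca-5,7,9-trien-2-one | COC1=C2[C@](O[Si](CC)(CC)CC)(C(C)C)CC(=O)[C@]2(C)C=CC(C)=C1
F7 | step 8 | C2 hydrazone of F6 | COC1=C2[C@](O[Si](CC)(CC)CC)(C(C)C)CC(=NN)[C@]2(C)C=CC(C)=C1
F0 | step 12 | none | none
F8 | step 11 | 4-methylbenzenesulfonylhydrazone of 23 | COC1=C2[C@](O[Si](CC)(CC)CC)(C(C)C)CC[C@]2(C=NNS(=O)(=O)c3ccc(C)cc3)C=CC(C)=C1
F9 | step 13 | 4β-hydroxy-10α-(4,4,5,5-tetramethyl-1,3,2-dioxaborolan-2-yl)-5αH-dauc-8-en-6-one | O=C1CC(C)=C[C@@H](B2OC(C)(C)C(C)(C)O2)[C@@]3(C)CC[C@@](O)(C(C)C)[C@H]13
F10 | step 16 | 10α-(triethylsilyloxy)-5αH-dauc-8-ene-4β,6β-diol | O[C@@H]1CC(C)=C[C@@H](O[Si](CC)(CC)CC)[C@@]2(C)CC[C@@](O)(C(C)C)[C@H]12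
A1 | alternative 1 | 10-O-sulfate monoester anion of the target | COc1ccc(C(=O)O[C@H]2CC(C)=C[C@@H](OS(=O)(=O)[O-])[C@@]3(C)CC[C@@](O)(C(C)C)[C@H]23)cc1
A2 | alternative 2 | cyclopentane-fused isoxazoline (ring C6, N, O, C4, C5) with the (Z)-iodoalkenyl arm on C6 and methyl and tert-butyldimethylsilyloxymethyl on C1 | I/C=C(C)\CC2=NO[C@@]3(C(C)C)CC[C@](C)(CO[Si](C)(C)C(C)(C)C)[C@@H]23
A3 | alternative 3 | trans-fused hydroazulen-6-one with C4 dioxolane and C10 tert-butyldimethylsilyl ether | O=C2CC(C)=C[C@@H](O[Si](C)(C)C(C)(C)C)[C@@]3(C)CCC4(OCCO4)[C@H]23
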